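**Retrosynthetic overview**
- Esters last: tiglate on O-8 and acetates on O-2/O-13 go onto the desilylated core. O-8 comes from γ-oxidation of the butenolide, and the C4 carbinol from a C4 ketone via methylenation and Markovnikov hydration.
- Key bond C7–C11: intermolecular aldol addition of a 3-silyloxypropanoate enolate (C11–C13) to the ring C α-silyloxy ketone, then lactonisation onto O-6 and E1cB elimination to the butenolide.
- Ring C (C6–C7): SmI2 pinacol closure of a β-oriented 3-oxopropyl chain onto the cyclobutanone, which enforces the cis-syn-cis fusion. The C10 quaternary centre comes from allylation followed by convex-face methylation.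
- Cyclobutane (C1–C10, C5–C6): [2+2] photocycloaddition of (S)-4-silyloxycyclopentenone (ring A, the only source of chirality) with allene, then ozonolysis to the cyclobutanone.
- Ring order: A (purchased) → cyclobutane → C → lactone.

**Conventions.** Labels used in all names: ring A = C1–C5 (C1, C5 ring-fusion CH; C2 = CH–O; C4 = C(CH3)(OH)); cyclobutane = C1, C5, C6, C10; ring C = C6–C10 (C8 = CH–O); lactone O6–C12(=O)–C11=C7; C13 = CH2O on C11; C14 = CH3 on C10; C15 = CH3 on C4. α = the convex face (the cyclobutane face carrying H-1 and H-5; on ring A cis to H-1/H-5, on ring C cis to C14/O-6); rings A and C both hang from the β face. TBS = tert-butyldimethylsilyl, TBDPS = tert-butyldiphenylsilyl, TMS = trimethylsilyl.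

**Assumption.** Enone 1 is bought as the single (S) enantiomer (both antipodes are catalogue compounds) and allene is bought as the gas.

Step 1
Reactants: 1 (S)-4-(tert-butyldimethylsilyloxy)cyclopent-2-en-1-one; 2 allene (propa-1,2-diene)
Product: 3 photoadduct, 4-(TBSO)-7-methylenebicyclo[3.2.0]heptan-2-one (C4 ketone, C6=CH2, C10H2, 2α-OTBS, H-1/H-5 cis)
Conditions: hν (450 W Hg lamp, Pyrex), excess 2, CH2Cl2, −78 °C
Reagents that add atoms: none
Why: Enone–allene [2+2] photocycloaddition gives the head-to-head (β,γ-unsaturated ketone) regioisomer with a cis ring fusion, and allene adds to the enone face anti to the silyloxy group, which sets H-1 and H-5 cis to O-2.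

Step 2
Reactants: 3
Product: 4 C4 ethylene ketal of 3
Conditions: 1,2-bis(trimethylsilyloxy)ethane, TMSOTf (cat.), CH2Cl2, −78 °C
Reagents that add atoms: 1,2-bis(trimethylsilyloxy)ethane, C[Si](C)(C)OCCO[Si](C)(C)C
Why: Noyori ketalisation masks the C4 ketone at low temperature without β-elimination of the silyloxy group, so the cyclobutanone made next is never part of a 1,3-diketone.

Step 3
Reactants: 4
Product: 6 C6 cyclobutanone (C4 ketal; 2α-OTBS), via spiro-ozonide 5 (not isolated)
Conditions: O3, CH2Cl2, −78 °C; then Me2S, −78 °C → rt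
Reagents that add atoms: ozone, [O-][O+]=O
Why: Ozonolysis (Criegee mechanism) of the exocyclic methylene with reductive work-up unveils the cyclobutanone that activates C10.

Step 4
Reactants: 6
Product: 8 10α-allyl cyclobutanone (10β-H), via lithium enolate 7 (not isolated)
Conditions: LiN(iPr)2, THF, −78 °C; then allyl bromide, DMPU, −78 → −30 °C
Reagents that add atoms: allyl bromide, C=CCBr
Why: Kinetic enolate alkylation at the only non-bridgehead α-carbon (C10) installs C7–C9; its configuration does not matter because step 5 re-enolises this centre.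

Step 5
Reactants: 8
Product: 10 10α-methyl-10β-allyl cyclobutanone, via potassium enolate 9 (not isolated)
Conditions: KN(SiMe3)2, THF, −78 → 0 °C; then MeI, −78 °C
Reagents that add atoms: iodomethane, CI
Why: In this second enolate alkylation MeI attacks the planar C10 enolate from the convex (α) face of the bicyclo[3.2.0]heptanone, so C14 ends α and the allyl chain is pushed β (endo), which fixes the quaternary C10 centre.

Step 6
Reactants: 10
Product: 12 diol with 10β-(3-hydroxypropyl) chain plus C6 cyclobutanol (C6 epimers), via bis-boron adduct 11 (not isolated)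
Conditions: 9-BBN (3 equiv), THF, 0 → 65 °C; then NaOH, H2O2, 0 °C → rt
Reagents that add atoms: hydrogen peroxide, OO
Why: Brown hydroboration–oxidation gives the anti-Markovnikov primary alcohol, and letting excess 9-BBN reduce the cyclobutanone first avoids Baeyer–Villiger cleavage of a cyclobutanone by alkaline peroxide.

Step 7
Reactants: 12
Product: 13 keto-aldehyde (C6 cyclobutanone, 10β-(3-oxopropyl) chain with C7 as CHO)
Conditions: Dess–Martin periodinane, NaHCO3, CH2Cl2, rt
Reagents that add atoms: none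
Why: Dess–Martin oxidation of both alcohols under buffered, non-enolising conditions restores the cyclobutanone and gives the aldehyde.

Step 8
Reactants: 13
Product: 14 tricyclic cis-syn-cis 6α,7α-diol (ring C closed)
Conditions: SmI2 (2.5 equiv), t-BuOH, THF, −78 °C → rt
Reagents that add atoms: none
Why: In this intramolecular pinacol (ketyl) coupling the aldehyde sits on the β chain and can reach the cyclobutanone only from the β face, so ring C closes cis-syn-cis with O-6 α, and samarium chelation gives the cis diol.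

Step 9
Reactants: 14
Product: 15 α-ketol (6α-OH, C7 ketone)
Conditions: IBX, DMSO, rt
Reagents that add atoms: none
Why: IBX oxidises the secondary alcohol of a 1,2-diol to the ketone without C–C cleavage and leaves the tertiary alcohol alone.

Step 10
Reactants: 15
Product: 16 6α-O-TMS ether of 15
Conditions: 1-(trimethylsilyl)imidazole, CH2Cl2, 0 °C → rt
Reagents that add atoms: 1-(trimethylsilyl)imidazole, C[Si](C)(C)n1ccnc1
Why: Neutral silylation caps the tertiary hydroxyl, which blocks α-ketol (acyloin) ring expansion of the 1-acylcyclobutanol and leaves a ketone ready for enolate addition.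

Step 11
Reactants: 17 methyl 3-hydroxypropanoate
Product: 18 methyl 3-(tert-butyldiphenylsilyloxy)propanoate
Conditions: TBDPSCl, imidazole, DMF, rt
Reagents that add atoms: tert-butyl(chloro)diphenylsilane, CC(C)(C)[Si](Cl)(c1ccccc1)c1ccccc1
Why: Standard silylation gives a C11–C13 ester whose β-silyloxy group is a poor leaving group, so its enolate survives at −78 °C.

Step 12
Reactants: 18 methyl 3-(tert-butyldiphenylsilyloxy)propanoate; 16 6α-O-TMS α-ketol
Product: 20 aldol adduct (7β-OH; 7α-CH(CO2Me)CH2OTBDPS; C11 epimers), via lithium ester enolate 19 (not isolated)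
Conditions: LiN(iPr)2, THF, −78 °C (18); then 16, −78 °C; NH4Cl aq
Reagents that add atoms: none
Why: Intermolecular aldol addition of the ester enolate to the C7 ketone from the open α face (the β face is the concave pocket) forms C7–C11 with C11 cis to O-6; the C11 configuration is irrelevant because it becomes sp2.

Step 13
Reactants: 20
Product: 21 hydroxy lactone (12,6α-olide, 7β-OH, H-11, 13-OTBDPS)
Conditions: K2CO3, MeOH, 0 °C
Reagents that add atoms: none
Why: Methanolysis of the TMS ether frees the C6 alkoxide, which lactonises onto the cis-disposed methyl ester (intramolecular transesterification to the γ-lactone).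

Step 14
Reactants: 21
Product: 23 butenolide (7(11)-en-12,6α-olide; C4 ketal; 2α-OTBS; 13-OTBDPS), via C7 trifluoroacetate 22 (not isolated)
Conditions: (CF3CO)2O, pyridine, DMAP, CH2Cl2, 0 °C; then DBU, rt
Reagents that add atoms: none
Why: Acylation of the tertiary alcohol followed by E1cB elimination through the lactone enolate gives the conjugated butenolide without a cation next to the cyclobutane.

Step 15
Reactants: 23
Product: 24 C4 ketone
Conditions: PPTS, acetone/H2O, 50 °C
Reagents that add atoms: water, O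
Why: Mild acid hydrolysis removes the ketal now that O-6 is acylated, so the β-acyloxy ketone cannot open the cyclobutane by retro-aldol.

Step 16
Reactants: 24
Product: 25 C4 exocyclic methylene (C15H2)
Conditions: Zn, CH2Br2, TiCl4, THF, 0 °C → rt
Reagents that add atoms: dibromomethane, BrCBr
Why: Lombardo–Takai methylenation is non-basic, so the β-silyloxy ketone does not eliminate and the lactone is untouched.

Step 17
Reactants: 25
Product: 27 tertiary alcohol (4α-OH; 4β-CH3), via organomercurial 26 (not isolated)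
Conditions: Hg(OAc)2, THF/H2O, rt; then NaBH4, NaOH aq, 0 °C
Reagents that add atoms: water, O
Why: In this oxymercuration–demercuration (Markovnikov hydration) water attacks C4 of the mercurinium ion from the only open (α) face, giving 4α-OH with C15 left in the β pocket, and no radical is generated at C4 next to the strained ring.

Step 18
Reactants: 27
Product: 28 silyl dienol ether (C12(OTMS)=C11, C7=C8, 4-OTMS)
Conditions: LiN(iPr)2 (2.5 equiv), Me3SiCl, THF, −78 → 0 °C; hexane filtration
Reagents that add atoms: chlorotrimethylsilane, C[Si](C)(C)Cl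
Why: The only γ-hydrogens of the butenolide are on C8 (C6 is quaternary), so deprotonation and O-silylation give the exocyclic vinylogous silyl ketene acetal, and the tertiary alkoxide is silylated as well.

Step 19
Reactants: 28
Product: 30 8α-hydroxy butenolide (4α-OH free), via bis-TMS ether 29 (not isolated)
Conditions: DMDO, acetone/CH2Cl2, −78 → 0 °C; then citric acid, MeOH, 0 °C
Reagents that add atoms: dimethyldioxirane, CC1(C)OO1
Why: In this vinylogous Rubottom oxidation the dioxirane attacks the γ-terminus C8 from the convex α face (as in the oxidation of 2-silyloxyfurans to γ-hydroxybutenolides), which restores the butenolide and sets 8α-O while C7 stays sp2.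

Step 20
Reactants: 30
Product: 31 8α-tiglate
Conditions: tigloyl chloride, pyridine, DMAP (cat.), CH2Cl2, 0 °C → rt
Reagents that add atoms: (E)-2-methylbut-2-enoyl chloride, C/C=C(\C)C(=O)Cl
Why: Acylation occurs at the only secondary hydroxyl (the tertiary C4–OH is inert), and pyridine as base keeps the E-configured conjugated acyl group intact.

Step 21
Reactants: 31
Product: 32 triol (2α-OH, 4α-OH, 13-OH; 8α-tiglate)
Conditions: HF·pyridine, pyridine, THF, 0 °C → rt
Reagents that add atoms: none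
Why: Buffered fluoride cleaves both silyl ethers without ionising the tertiary alcohol or touching the esters.

Step 22
Reactants: 32
Product: 33 target
Conditions: Ac2O, pyridine, DMAP (cat.), CH2Cl2, 0 °C
Reagents that add atoms: acetic anhydride, CC(=O)OC(C)=O
Why: Acetylation takes the primary and secondary hydroxyls while the hindered tertiary C4–OH stays free.

**Compound list**
1 | (S)-4-(tert-butyldimethylsilyloxy)cyclopent-2-en-1-one | O=C1C=C[C@@H](O[Si](C)(C)C(C)(C)C)C1 | starting material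
2 | allene (propa-1,2-diene) | C=C=C | starting material
3 | photoadduct: C4 ketone, C6=CH2, C10H2, 2α-OTBS, H-1/H-5 α | C1[C@@H]2[C@@H](O[Si](C)(C)C(C)(C)C)CC(=O)[C@@H]2C1=C | intermediate
4 | C4 ethylene ketal of 3 | C1[C@@H]2[C@@H](O[Si](C)(C)C(C)(C)C)CC3(OCCO3)[C@@H]2C1=C | intermediate
5 | spiro-1,2,4-trioxolane (ozonide) at C6 of 4 | C1[C@@H]2[C@@H](O[Si](C)(C)C(C)(C)C)CC3(OCCO3)[C@@H]2C14OCOO4 | intermediate
6 | C6 cyclobutanone, C4 ketal, 2α-OTBS | C1[C@@H]2[C@@H](O[Si](C)(C)C(C)(C)C)CC3(OCCO3)[C@@H]2C1=O | intermediate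
7 | lithium enolate of 6 (C6(OLi)=C10) | [Li]OC1=C[C@@H]2[C@@H](O[Si](C)(C)C(C)(C)C)CC3(OCCO3)[C@@H]21 | intermediate
8 | 10α-allyl cyclobutanone (10β-H) | C=CC[C@H]1[C@@H]2[C@@H](O[Si](C)(C)C(C)(C)C)CC3(OCCO3)[C@@H]2C1=O | intermediate
9 | potassium enolate of 8 | [K]OC1=C(CC=C)[C@@H]2[C@@H](O[Si](C)(C)C(C)(C)C)CC3(OCCO3)[C@@H]21 | intermediate
10 | 10α-methyl-10β-allyl cyclobutanone | C=CC[C@]1(C)[C@@H]2[C@@H](O[Si](C)(C)C(C)(C)C)CC3(OCCO3)[C@@H]2C1=O | intermediate
11 | bis(9-borabicyclo[3.3.1]nonan-9-yl) adduct: C7–B alkylborane and C6–O borinate | B1(C2CCCC1CCC2)CCC[C@]3(C)[C@@H]4[C@@H](O[Si](C)(C)C(C)(C)C)CC5(OCCO5)[C@@H]4C3OB6C7CCCC6CCC7 | intermediate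
12 | diol: 10β-(3-hydroxypropyl), C6 cyclobutanol (C6 epimers) | OCCC[C@]1(C)[C@@H]2[C@@H](O[Si](C)(C)C(C)(C)C)CC3(OCCO3)[C@@H]2C1O | intermediate
13 | keto-aldehyde: C6 cyclobutanone, 10β-(3-oxopropyl) | O=CCC[C@]1(C)[C@@H]2[C@@H](O[Si](C)(C)C(C)(C)C)CC3(OCCO3)[C@@H]2C1=O | intermediate
14 | tricyclic cis-syn-cis 6α,7α-diol | O[C@H]1CC[C@]2(C)[C@@H]3[C@@H](O[Si](C)(C)C(C)(C)C)CC4(OCCO4)[C@@H]3[C@@]21O | intermediate
15 | α-ketol: 6α-OH, C7 ketone | O=C1CC[C@]2(C)[C@@H]3[C@@H](O[Si](C)(C)C(C)(C)C)CC4(OCCO4)[C@@H]3[C@@]21O | intermediate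
16 | 6α-O-TMS ether of 15 | O=C1CC[C@]2(C)[C@@H]3[C@@H](O[Si](C)(C)C(C)(C)C)CC4(OCCO4)[C@@H]3[C@@]21O[Si](C)(C)C | intermediate
17 | methyl 3-hydroxypropanoate | COC(=O)CCO | starting material
18 | methyl 3-(tert-butyldiphenylsilyloxy)propanoate | COC(=O)CCO[Si](c1ccccc1)(c1ccccc1)C(C)(C)C | intermediate
19 | lithium enolate of 18 | COC(O[Li])=CCO[Si](c1ccccc1)(c1ccccc1)C(C)(C)C | intermediate
20 | aldol adduct: 7β-OH, 7α-CH(CO2Me)CH2OTBDPS, 6α-OTMS (C11 epimers) | COC(=O)C(CO[Si](c1ccccc1)(c1ccccc1)C(C)(C)C)[C@@]1(O)CC[C@]2(C)[C@@H]3[C@@H](O[Si](C)(C)C(C)(C)C)CC4(OCCO4)[C@@H]3[C@@]21O[Si](C)(C)C | intermediate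
21 | hydroxy lactone: 12,6α-olide, 7β-OH, 13-OTBDPS (C11 epimers) | C1C[C@]2(C)[C@@H]3[C@@H](O[Si](C)(C)C(C)(C)C)CC4(OCCO4)[C@@H]3[C@@]23OC(=O)C(CO[Si](c5ccccc5)(c5ccccc5)C(C)(C)C)[C@@]13O | intermediate
22 | 7β-O-trifluoroacetate of 21 | C1C[C@]2(C)[C@@H]3[C@@H](O[Si](C)(C)C(C)(C)C)CC4(OCCO4)[C@@H]3[C@@]23OC(=O)C(CO[Si](c5ccccc5)(c5ccccc5)C(C)(C)C)[C@@]13OC(=O)C(F)(F)F | intermediate
23 | butenolide (7(11)-en-12,6α-olide), C4 ketal, 2α-OTBS, 13-OTBDPS | C1C[C@]2(C)[C@@H]3[C@@H](O[Si](C)(C)C(C)(C)C)CC4(OCCO4)[C@@H]3[C@@]23OC(=O)C(CO[Si](c5ccccc5)(c5ccccc5)C(C)(C)C)=C13 | intermediate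
24 | C4 ketone butenolide | C1C[C@]2(C)[C@@H]3[C@@H](O[Si](C)(C)C(C)(C)C)CC(=O)[C@@H]3[C@@]23OC(=O)C(CO[Si](c4ccccc4)(c4ccccc4)C(C)(C)C)=C13 | intermediate
25 | C4 exocyclic methylene butenolide | C1C[C@]2(C)[C@@H]3[C@@H](O[Si](C)(C)C(C)(C)C)CC(=C)[C@@H]3[C@@]23OC(=O)C(CO[Si](c4ccccc4)(c4ccccc4)C(C)(C)C)=C13 | intermediate
26 | 4α-hydroxy-15-(acetoxymercurio) adduct | C1C[C@]2(C)[C@@H]3[C@@H](O[Si](C)(C)C(C)(C)C)C[C@@](C[Hg]OC(C)=O)(O)[C@@H]3[C@@]23OC(=O)C(CO[Si](c4ccccc4)(c4ccccc4)C(C)(C)C)=C13 | intermediate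
27 | tertiary alcohol: 4α-OH, 4β-CH3 | C1C[C@]2(C)[C@@H]3[C@@H](O[Si](C)(C)C(C)(C)C)C[C@@](C)(O)[C@@H]3[C@@]23OC(=O)C(CO[Si](c4ccccc4)(c4ccccc4)C(C)(C)C)=C13 | intermediate
28 | silyl dienol ether: C12(OTMS)=C11, C7=C8, 4-OTMS | C=1C[C@]2(C)[C@@H]3[C@@H](O[Si](C)(C)C(C)(C)C)C[C@@](C)(O[Si](C)(C)C)[C@@H]3[C@@]23OC(O[Si](C)(C)C)=C(CO[Si](c4ccccc4)(c4ccccc4)C(C)(C)C)C=13 | intermediate
29 | 8α-OTMS, 4α-OTMS butenolide | C[Si](C)(C)O[C@H]1C[C@]2(C)[C@@H]3[C@@H](O[Si](C)(C)C(C)(C)C)C[C@@](C)(O[Si](C)(C)C)[C@@H]3[C@@]23OC(=O)C(CO[Si](c4ccccc4)(c4ccccc4)C(C)(C)C)=C13 | intermediate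
30 | 8α-hydroxy butenolide (4α-OH, 2α-OTBS, 13-OTBDPS) | O[C@H]1C[C@]2(C)[C@@H]3[C@@H](O[Si](C)(C)C(C)(C)C)C[C@@](C)(O)[C@@H]3[C@@]23OC(=O)C(CO[Si](c4ccccc4)(c4ccccc4)C(C)(C)C)=C13 | intermediate
31 | 8α-tiglate (4α-OH, 2α-OTBS, 13-OTBDPS) | C/C=C(\C)C(=O)O[C@H]1C[C@]2(C)[C@@H]3[C@@H](O[Si](C)(C)C(C)(C)C)C[C@@](C)(O)[C@@H]3[C@@]23OC(=O)C(CO[Si](c4ccccc4)(c4ccccc4)C(C)(C)C)=C13 | intermediate
32 | triol: 2α-OH, 4α-OH, 13-OH, 8α-tiglate | C/C=C(\C)C(=O)O[C@H]1C[C@]2(C)[C@@H]3[C@@H](O)C[C@@](C)(O)[C@@H]3[C@@]23OC(=O)C(CO)=C13 | intermediate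
33 | CNP0210373.1: 2α,13-diacetoxy-4α-hydroxy-8α-tigloyloxy-7(11)-en-12,6α-olide, (1R,2S,4R,5R,6R,8S,10R) in the labels above | C/C=C(\C)C(=O)O[C@H]1C[C@]2(C)[C@@H]3[C@@H](OC(C)=O)C[C@@](C)(O)[C@@H]3[C@@]23OC(=O)C(COC(C)=O)=C13 | target

**Totals.** 22 steps in all; the longest linear sequence is 21 steps (steps 1–10 and 12–22; step 11 is the one-step side branch).

**Steps most likely to fail, with fallbacks**

Step 12. Ketone 16 is enolisable at C8 and hindered, and the aldolate can revert. The fallback delivers C11–C13 from O-6 instead. It sets out from α-ketol 15: warming with Meldrum's acid (toluene, 80 °C) acylates the tertiary hydroxyl to give the O-6 hydrogen malonate F1. Piperidinium acetate (CH2Cl2, rt) then closes the ring by intramolecular Knoevenagel condensation onto the C7 ketone, giving the 11-carboxy butenolide F2. BH3·SMe2 (THF, 0 °C) reduces only the carboxylic acid to the 13-hydroxy butenolide F3, and TBDPSCl/imidazole gives 23, where the main route resumes at step 15.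

Step 17. The partial positive charge at C4 in the mercurinium ion lies next to the strained C5–C6 bond and could trigger ring expansion. The fallback is a hydrogen-atom-transfer (Mukaiyama) hydration, a radical pathway instead of an ionic one. It sets out from 25: Co(acac)2 (cat.), PhSiH3 and pressurised O2 in i-PrOH/THF at 0 °C give 27 directly, with O2 again entering from the α face. The high O2 pressure is needed so that capture of the C4 radical outruns β-scission of the cyclobutane. No new isolated compound is involved, and the route resumes at 27.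

Step 19. The silyl dienol ether 28 could be oxidised at C11 instead of C8, or simply hydrolyse back to 27. The fallback sets out from 27: LiN(iPr)2 (2.2 equiv, THF, −78 °C) followed by an AcOH quench gives, by kinetic α-protonation, the deconjugated lactone F4 (C7=C8, H on C11). A Schenck ene reaction with singlet oxygen (O2, tetraphenylporphyrin, hν, CH2Cl2, −30 °C) abstracts H-11 and delivers oxygen to C8 from the α face, giving the 8α-hydroperoxy butenolide F5. PPh3 reduces it to 30, where the route resumes at step 20.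

**Further compounds**
F1 | step 12 | O-6 hydrogen malonate of α-ketol 15 | O=C1CC[C@]2(C)[C@@H]3[C@@H](O[Si](C)(C)C(C)(C)C)CC4(OCCO4)[C@@H]3[C@@]21OC(=O)CC(O)=O
F2 | step 12 | 11-carboxy butenolide (C4 ketal, 2α-OTBS) | C1C[C@]2(C)[C@@H]3[C@@H](O[Si](C)(C)C(C)(C)C)CC4(OCCO4)[C@@H]3[C@@]23OC(=O)C(C(O)=O)=C13
F3 | step 12 | 13-hydroxy butenolide (C4 ketal, 2α-OTBS) | C1C[C@]2(C)[C@@H]3[C@@H](O[Si](C)(C)C(C)(C)C)CC4(OCCO4)[C@@H]3[C@@]23OC(=O)C(CO)=C13
F0 | step 17 | none | none
F4 | step 19 | deconjugated lactone (C7=C8, H-11; 4α-OH, 2α-OTBS, 13-OTBDPS) | C=1C[C@]2(C)[C@@H]3[C@@H](O[Si](C)(C)C(C)(C)C)C[C@@](C)(O)[C@@H]3[C@@]23OC(=O)C(CO[Si](c4ccccc4)(c4ccccc4)C(C)(C)C)C=13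
F5 | step 19 | 8α-hydroperoxy butenolide (4α-OH, 2α-OTBS, 13-OTBDPS) | OO[C@H]1C[C@]2(C)[C@@H]3[C@@H](O[Si](C)(C)C(C)(C)C)C[C@@](C)(O)[C@@H]3[C@@]23OC(=O)C(CO[Si](c4ccccc4)(c4ccccc4)C(C)(C)C)=C13
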